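**Plan**
- Cuts: C2–C1' and O1–C2 (retro oxa-Michael/Knoevenagel) release syncarpic acid and a bicyclic lactol. Next come C4a–C5 and C8–C8a of the fused carbocycle, then the C4a–C8a alkyne carbon, then C3–C4.
- Enabling feature: once C5 is joined to C8, the run C5(=O)–C6Me2–C7(=O)–C8Me2 of the fused ring is the strained, non-enolisable, symmetric 2,2,4,4-tetramethylcyclobutane-1,3-dione. The remainder, C4a=C8a–O1, is an ynolate (C≡C–O⁻), so the six-membered ring can arise by insertion of two carbons into a four-membered ring.
- Forward order: a nitro-Michael addition joins C3–C4. Nitro → aldehyde → alkyne supplies C4a and C8a. The ynolate ring expansion builds the carbocycle and its acid quench closes the pyran as a lactol. The pendant ring, made by dearomatising methylation of phloroacetophenone, is attached last.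
- Stereochemistry: C3 and C4 come together from the amine-catalysed syn-selective Michael addition. C2 is set under thermodynamic control in the reversible final oxa-Michael closure.

Key step: step 5

Remark: chromene numbering of the target (O1, C2, C3, C4, C4a, C5–C8, C8a) is used for all intermediates. The hemiacetal carbon of the lactol from step 5 is an equilibrating anomeric mixture and is written without configuration.

**Step 1**
Reactants: 1 3-methylbutanal; 2 nitromethane
Product: 4 (E)-4-methyl-1-nitropent-1-ene, via nitroaldol 3 (not isolated)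
Conditions: 2 (5 equiv), KOt-Bu (5 mol %), THF/t-BuOH, 0 °C; then MsCl, Et3N (2.2 equiv), CH2Cl2, 0 °C
Reagents that add atoms: none
Why: Henry addition followed by mesylation and E1cB elimination is the standard route to aliphatic nitroalkenes and should give the conjugated E isomer, with no stereocentre surviving.

**Step 2**
Reactants: 1 3-methylbutanal; 4 (E)-4-methyl-1-nitropent-1-ene
Product: 6 (2S,3S)-1,1-dimethoxy-5-methyl-3-(nitromethyl)-2-(propan-2-yl)hexane, via nitro aldehyde 5 (not isolated)
Conditions: (R)-α,α-diphenylprolinol trimethylsilyl ether (10 mol %), 4-nitrophenol (10 mol %), toluene, 0 °C to rt; then HC(OMe)3, MeOH, p-TsOH·H2O (cat.), rt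
Reagents that add atoms: trimethyl orthoformate, COC(OC)OC
Why: Enamine-catalysed Michael addition, in which the E-enamine of 1, shielded on one face by the (R)-catalyst, adds to the E-nitroalkene through the synclinal transition state and sets C3 and C4 together as the syn (S,S) pair, after which immediate acetalisation locks the epimerisable C3.

**Step 3**
Reactants: 6 (2S,3S)-1,1-dimethoxy-5-methyl-3-(nitromethyl)-2-(propan-2-yl)hexane
Product: 8 (2S,3S)-3-(dimethoxymethyl)-4-methyl-2-(2-methylpropyl)pentanal, via sodium nitronate 7 (not isolated)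
Conditions: NaOMe (1.0 equiv), MeOH, 0 °C; O3, MeOH/CH2Cl2, −78 °C, stopped at the first blue colour; N2 purge, pH 7 buffer
Reagents that add atoms: ozone, [O-][O+]=O
Why: The oxidative Nef reaction (ozonolysis of the nitronate C=N bond) runs under basic, non-aqueous conditions that spare the acetal, and low temperature with one equivalent of base should keep the new α-centre C4 intact.

**Step 4**
Reactants: 8 (2S,3S)-3-(dimethoxymethyl)-4-methyl-2-(2-methylpropyl)pentanal
Product: 9 (3S,4S)-4-(dimethoxymethyl)-5-methyl-3-(2-methylpropyl)hex-1-yne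
Conditions: dimethyl (1-diazo-2-oxopropyl)phosphonate, K2CO3, MeOH, 0 °C to rt
Reagents that add atoms: dimethyl (1-diazo-2-oxopropyl)phosphonate, CC(=O)C(=[N+]=[N-])P(=O)(OC)OC
Why: Seyferth-Gilbert homologation in the Ohira-Bestmann variant adds the carbon that becomes C8a, under carbonate conditions mild enough for α-branched dialkyl aldehydes to keep their configuration.

**Step 5**
Reactants: 9 (3S,4S)-4-(dimethoxymethyl)-5-methyl-3-(2-methylpropyl)hex-1-yne; 10 2,2,4,4-tetramethylcyclobutane-1,3-dione
Product: 16 (3S,4S)-2-hydroxy-6,6,8,8-tetramethyl-4-(2-methylpropyl)-3-(propan-2-yl)-3,4-dihydro-2H-chromene-5,7(6H,8H)-dione (anomeric mixture), via lithium acetylide 11 (not isolated), via lithium ynolate 12 (not isolated), via ketene cyclobutanolate 13 (not isolated), via acylketene enolate 14 (not isolated), via triketone enolate 15 (not isolated)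
Conditions: n-BuLi (1.0 equiv), THF, −78 °C; t-BuOOLi (from anhydrous t-BuOOH and n-BuLi, THF, −78 °C), −78 to 0 °C; 10 (1.5 equiv), −78 °C to rt; then 1 M HCl, THF, rt
Reagents that add atoms: tert-butyl hydroperoxide, CC(C)(C)OO; water, O
Why: Proposed new method: the unhindered sp carbon of ynolate 12 adds to one of the two equivalent, strain-activated carbonyl groups of 10, cyclobutanolate 13 releases the ring strain by retro-Claisen cleavage of the adjacent C(O)–CMe2 bond, and the tertiary enolate carbon of 14 then attacks the acylketene carbon, so that C4a and C8a end up inserted between C5 and C8 and the four-membered ring has become the six-membered one, held as the delocalised triketone enolate 15. The closest known reaction types are the oxidation of lithium acetylides to ynolates with t-BuOOLi, the addition of ynolates to ketones (which normally ends in a β-lactone enolate and olefination), the ring cleavage of 10 by carbon and oxygen nucleophiles, and the base-induced closure of dimethylketene oligomer esters to hexamethylcyclohexane-1,3,5-trione. The carbocycle closes by 6-(enolendo)-exo-dig C-acylation, and after the acid quench has hydrolysed the acetal the pyran closes by 6-exo-trig addition of the C8a enol oxygen to the C2 aldehyde. C3 and C4 carry no acidified hydrogen in 11–15 and are carried through unchanged, and the only new centre, the hemiacetal carbon C2, is an uncontrolled equilibrating mixture that step 8 erases. The step needs C–C cleavage in 13 to outrun closure to the spiro β-lactone enolate and C-acylation to win over O-acylation in 14; ring strain together with the crowding of a spiro centre between two CMe2 groups favours the first, and the second is favoured because only C-acylation ends in the stabilised enolate 15. Because C4a bears no hydrogen in 13 and 14 the tertiary enolate cannot be lost by proton transfer, as it would be with the corresponding ester enolate, and the symmetry of 10 leaves no regiochemical choice.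

**Step 6**
Reactants: 17 1-(2,4,6-trihydroxyphenyl)ethanone
Product: 18 4-acetyl-5-hydroxy-2,2,6,6-tetramethylcyclohex-4-ene-1,3-dione
Conditions: MeI (excess), NaOMe, MeOH, reflux
Reagents that add atoms: iodomethane, CI
Why: Exhaustive base-mediated C-methylation of an acylphloroglucinol is a well-known dearomatisation that installs both gem-dimethyl groups while the acetyl group blocks the third ring carbon.

**Step 7**
Reactants: 18 4-acetyl-5-hydroxy-2,2,6,6-tetramethylcyclohex-4-ene-1,3-dione
Product: 19 syncarpic acid (5-hydroxy-2,2,6,6-tetramethylcyclohex-4-ene-1,3-dione)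
Conditions: 6 M aq HCl, reflux
Reagents that add atoms: none
Why: Acid-promoted retro-Claisen deacylation of a 2-acyl-1,3-dione is the standard release of syncarpic acid.

**Step 8**
Reactants: 16 (3S,4S)-2-hydroxy-6,6,8,8-tetramethyl-4-(2-methylpropyl)-3-(propan-2-yl)-3,4-dihydro-2H-chromene-5,7(6H,8H)-dione; 19 syncarpic acid
Product: 21 ericifolione, via alkylidene triketone 20 (not isolated)
Conditions: 19 (1.0 equiv), ethylenediammonium diacetate (10 mol %), CH2Cl2, 4 Å MS, rt, then 40 °C until the C2 epimers have converged
Reagents that add atoms: none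
Why: Domino Knoevenagel condensation/oxa-Michael addition, in which the ring-chain tautomer of 16 exposes the C2 aldehyde, condensation with 19 gives 20, and its reversible 6-exo-trig closure by the C8a enol oxygen should settle C2 thermodynamically as 2R, with the bulky ring equatorial and cis to the C3 isopropyl group, which stays trans-diaxial to the C4 isobutyl group to avoid the C5 carbonyl.

**Compound list**
1 | 3-methylbutanal | CC(C)CC=O | starting material
2 | nitromethane | C[N+](=O)[O-] | starting material
3 | 4-methyl-1-nitropentan-2-ol (racemic, not isolated) | CC(C)CC(O)C[N+](=O)[O-] | intermediate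
4 | (E)-4-methyl-1-nitropent-1-ene | CC(C)C/C=C/[N+](=O)[O-] | intermediate
5 | (2S,3S)-5-methyl-3-(nitromethyl)-2-(propan-2-yl)hexanal (not isolated) | CC(C)C[C@@H]([C@H](C(C)C)C=O)C[N+](=O)[O-] | intermediate
6 | (2S,3S)-1,1-dimethoxy-5-methyl-3-(nitromethyl)-2-(propan-2-yl)hexane | CC(C)C[C@@H]([C@H](C(C)C)C(OC)OC)C[N+](=O)[O-] | intermediate
7 | sodium nitronate of 6 (not isolated) | CC(C)C[C@@H]([C@H](C(C)C)C(OC)OC)C=[N+]([O-])[O-].[Na+] | intermediate
8 | (2S,3S)-3-(dimethoxymethyl)-4-methyl-2-(2-methylpropyl)pentanal | CC(C)C[C@@H]([C@H](C(C)C)C(OC)OC)C=O | intermediate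
9 | (3S,4S)-4-(dimethoxymethyl)-5-methyl-3-(2-methylpropyl)hex-1-yne | CC(C)C[C@@H]([C@H](C(C)C)C(OC)OC)C#C | intermediate
10 | 2,2,4,4-tetramethylcyclobutane-1,3-dione | CC1(C)C(=O)C(C)(C)C1=O | starting material
11 | lithium acetylide of 9 (not isolated) | CC(C)C[C@@H]([C@H](C(C)C)C(OC)OC)C#[C-].[Li+] | intermediate
12 | lithium ynolate from 9 (not isolated) | CC(C)C[C@@H]([C@H](C(C)C)C(OC)OC)C#C[O-].[Li+] | intermediate
13 | ketene cyclobutanolate, adduct of 12 to 10 (not isolated) | CC(C)C[C@@H]([C@H](C(C)C)C(OC)OC)C(=C=O)C1([O-])C(C)(C)C(=O)C1(C)C.[Li+] | intermediate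
14 | ring-opened acylketene enolate (not isolated) | CC(C)C[C@@H]([C@H](C(C)C)C(OC)OC)C(=C=O)C(=O)C(C)(C)C([O-])=C(C)C.[Li+] | intermediate
15 | lithium enolate of 5-hydroxy-4-[(2S,3S)-1,1-dimethoxy-5-methyl-2-(propan-2-yl)hexan-3-yl]-2,2,6,6-tetramethylcyclohex-4-ene-1,3-dione (not isolated) | CC(C)C[C@@H]([C@H](C(C)C)C(OC)OC)C1=C([O-])C(C)(C)C(=O)C(C)(C)C1=O.[Li+] | intermediate
16 | (3S,4S)-2-hydroxy-6,6,8,8-tetramethyl-4-(2-methylpropyl)-3-(propan-2-yl)-3,4-dihydro-2H-chromene-5,7(6H,8H)-dione (anomeric mixture) | CC(C)C[C@@H]1C2=C(OC(O)[C@H]1C(C)C)C(C)(C)C(=O)C(C)(C)C2=O | intermediate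
17 | 1-(2,4,6-trihydroxyphenyl)ethanone | CC(=O)c1c(O)cc(O)cc1O | starting material
18 | 4-acetyl-5-hydroxy-2,2,6,6-tetramethylcyclohex-4-ene-1,3-dione | CC(=O)C1=C(O)C(C)(C)C(=O)C(C)(C)C1=O | intermediate
19 | syncarpic acid (5-hydroxy-2,2,6,6-tetramethylcyclohex-4-ene-1,3-dione) | CC1(C)C(O)=CC(=O)C(C)(C)C1=O | intermediate
20 | open alkylidene triketone, C3/C4 arranged in space as in 16 (not isolated) | CC(C)C[C@@H]([C@H](C(C)C)C=C1C(=O)C(C)(C)C(=O)C(C)(C)C1=O)C2=C(O)C(C)(C)C(=O)C(C)(C)C2=O | intermediate
21 | ericifolione, (2R,3S,4S)-2-(2-hydroxy-3,3,5,5-tetramethyl-4,6-dioxocyclohex-1-en-1-yl)-6,6,8,8-tetramethyl-4-(2-methylpropyl)-3-(propan-2-yl)-3,4-dihydro-2H-chromene-5,7(6H,8H)-dione | CC(C)C[C@@H]1C2=C(O[C@@H](C3=C(O)C(C)(C)C(=O)C(C)(C)C3=O)[C@H]1C(C)C)C(C)(C)C(=O)C(C)(C)C2=O | target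

**Step count and risks**

Total step count: 8. Longest linear sequence: 6 (steps 1, 2, 3, 4, 5, 8).

**Step 5 (Proposed new method).**
- Possible failures:
  - collapse of the ketene alkoxide to the spiro β-lactone enolate, followed by olefination;
  - O-acylation instead of C-acylation of the tertiary enolate;
  - interception of the acylketene, or consumption of the dione, by tert-butoxide.
- The fallback uses known chemistry and takes the fused ring in its final size. It sets out from 19 and 1 and returns at 16.
- Knoevenagel condensation of 19 with 1 (piperidine/AcOH or proline, CH2Cl2) gives 2-(3-methylbutylidene)-4,4,6,6-tetramethylcyclohexane-1,3,5-trione F1.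
- The enamine of a second equivalent of 1 with the same (R)-catalyst then adds to F1. This is a Michael addition/hemiacetalisation, the inverse-demand oxa-Diels-Alder manifold of alkylidene 1,3-diones, and it gives 16 after hydrolysis of the aminal.

**Step 8.**
- Possible failures:
  - insufficient bias or incomplete equilibration at C2;
  - erosion of C3 by enamine formation or γ-deprotonation of the alkylidene;
  - addition of a second nucleophile to the alkylidene.
- The fallback separates C–C bond formation from the equilibration and uses pre-activated partners without amine or protic acid. It sets out from 16 and 19 and returns at 21.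
- 16 is acetylated (Ac2O, pyridine) to the anomeric acetate F2, and 19 is silylated (TMSCl, Et3N) to its trimethylsilyl enol ether F3.
- The two are joined by TMSOTf in CH2Cl2 at −78 °C (Mukaiyama-type C-glycosylation).
- The C2 epimers are then equilibrated in a separate, short operation with catalytic Et3N in toluene through the retro-oxa-Michael/oxa-Michael pair, giving 21.

**Step 3.**
- Possible failures:
  - epimerisation of C4 once the aldehyde is liberated in basic methanol;
  - over-oxidation;
  - attack of ozone on the acetal C–H.
- The fallback avoids both the aldehyde and the alkyne. It sets out from 6 and returns at 12.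
- The potassium nitronate of 6 is oxidised with excess basic KMnO4 to (2S,3S)-3-(dimethoxymethyl)-4-methyl-2-(2-methylpropyl)pentanoic acid F4, which is esterified (MeI, K2CO3, DMF) to the methyl ester F5.
- Kowalski homologation conditions (CH2Br2, LiTMP, THF, −78 °C; LiHMDS; then n-BuLi, −78 °C to rt) take F5 through the lithium α,α-dibromo enolate F6. Bromine-lithium exchange and a 1,2-shift of C4 with retention then give ynolate 12, which is used directly with 10 as in step 5.

**Further compounds**
F1 | step 5 | 2-(3-methylbutylidene)-4,4,6,6-tetramethylcyclohexane-1,3,5-trione | CC(C)CC=C1C(=O)C(C)(C)C(=O)C(C)(C)C1=O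
F2 | step 8 | (3S,4S)-6,6,8,8-tetramethyl-4-(2-methylpropyl)-5,7-dioxo-3-(propan-2-yl)-3,4,5,6,7,8-hexahydro-2H-chromen-2-yl acetate (anomeric mixture) | CC(C)C[C@@H]1C2=C(OC(OC(C)=O)[C@H]1C(C)C)C(C)(C)C(=O)C(C)(C)C2=O
F3 | step 8 | 2,2,6,6-tetramethyl-5-(trimethylsilyloxy)cyclohex-4-ene-1,3-dione | CC1(C)C(O[Si](C)(C)C)=CC(=O)C(C)(C)C1=O
F4 | step 3 | (2S,3S)-3-(dimethoxymethyl)-4-methyl-2-(2-methylpropyl)pentanoic acid | CC(C)C[C@@H]([C@H](C(C)C)C(OC)OC)C(=O)O
F5 | step 3 | methyl (2S,3S)-3-(dimethoxymethyl)-4-methyl-2-(2-methylpropyl)pentanoate | CC(C)C[C@@H]([C@H](C(C)C)C(OC)OC)C(=O)OC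
F6 | step 3 | lithium α,α-dibromo enolate derived from F5 | CC(C)C[C@@H]([C@H](C(C)C)C(OC)OC)C([O-])=C(Br)Br.[Li+]
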